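**Retrosynthetic overview**

1. The bridged ketal is a masked flavanone. Opening the C4–O–C2' bridge (ketal ring, closed last) gives a (2R)-2',6'-dihydroxyflavanone, so C2 is the only stereocentre that has to be made and C4 follows from it.
2. The C4 carbonyl is traced back to the C4–OMe group of a 2,4-cis-4-methoxyflavan (hydrolysis, then oxidation).
3. Key disconnection in ring C: this ring holds the oxadiene O1=C8a–C4a=C4 of a ring A ortho-quinone methide joined to the two-carbon unit C3–C2 that carries ring B. Cutting C3–C4 and O1–C2 gives a ring A salicylaldehyde, trimethyl orthoformate and a 2,6-bis(silyloxy)styrene, to be united in a chiral phosphoric acid-catalysed [4+2] reaction.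
4. Salicylaldehyde: 5-methoxyresorcinol, C2 prenylation by directed metalation, prenal annulation (dimethylpyran ring; the symmetric diol allows one regioisomer only), ortho-formylation. Styrene: 2,6-dihydroxybenzaldehyde, silylation, Wittig methylenation.
5. Ring order: rings A and B are bought, then the dimethylpyran ring (step 4), ring C (step 8) and the ketal ring (step 11).

Key step: step 8

Remark on naming: flavan locants are used (O1, C2 bearing ring B, C3, C4, C4a, C5–C8, C8a; ring B C1'–C6'). "Prenyl" is 3-methylbut-2-en-1-yl. The dimethylpyran ring (1''–6'') has its oxygen on C7 and its CH=CH on C6.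

Assumption: the sense of induction of the acid in step 8 cannot be derived with certainty; the (R)-acid is written, and its mirror image is to be used if the first run leads into the 2S series.

**Route**

Step 1
Reactants: 1 5-methoxyresorcinol
Product: 2 1-methoxy-3,5-bis(methoxymethoxy)benzene
Conditions: MOMCl (2.5 equiv), iPr2NEt (3 equiv), CH2Cl2, 0 °C → rt
Reagents that add atoms: chloromethyl methyl ether, COCCl
Why: Base-mediated O-alkylation of both phenols with the reactive α-chloro ether (Williamson-type) should install the two acetal groups that later direct the metalation.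

Step 2
Reactants: 2 1-methoxy-3,5-bis(methoxymethoxy)benzene; 3 prenyl bromide (1-bromo-3-methylbut-2-ene)
Product: 5 5-methoxy-1,3-bis(methoxymethoxy)-2-(3-methylbut-2-en-1-yl)benzene, via aryllithium 4 (not isolated)
Conditions: n-BuLi (1.1 equiv), THF, 0 °C; then CuI (10 mol %), 3, −78 °C → rt
Reagents that add atoms: none
Why: Directed ortho-metalation: the proton between the two chelating methoxymethoxy groups is the most acidic on the ring, so lithiation should occur there rather than at the positions flanked by one methoxymethoxy and the methoxy group, and aryllithium 4 is then alkylated at the primary carbon of the allylic bromide (copper-catalysed SN2 coupling).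

Step 3
Reactants: 5 5-methoxy-1,3-bis(methoxymethoxy)-2-(3-methylbut-2-en-1-yl)benzene
Product: 6 5-methoxy-2-(3-methylbut-2-en-1-yl)benzene-1,3-diol
Conditions: HCl (conc., cat.), MeOH, 40 °C
Reagents that add atoms: none
Why: Acid-catalysed transacetalisation of the two methoxymethyl ethers to methanol should proceed under conditions mild enough to leave the prenyl group uncyclised, and gives back the symmetric resorcinol.

Step 4
Reactants: 6 5-methoxy-2-(3-methylbut-2-en-1-yl)benzene-1,3-diol; 7 3-methylbut-2-enal
Product: 9 5-methoxy-2,2-dimethyl-8-(3-methylbut-2-en-1-yl)-2H-chromen-7-ol, via oxatriene 8 (not isolated)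
Conditions: ethylenediammonium diacetate (10 mol %), 7 (1.1 equiv), PhMe, reflux
Reagents that add atoms: none
Why: Amine-catalysed Knoevenagel-type condensation at a ring carbon ortho to a hydroxyl gives the 1-oxatriene 8, which closes by oxa-6π-electrocyclisation (formal [3+3] chromene annulation); the two free ortho positions of 6 are equivalent, so one regioisomer only can arise, and keeping 7 near one equivalent limits a second annulation.

Step 5
Reactants: 9 5-methoxy-2,2-dimethyl-8-(3-methylbut-2-en-1-yl)-2H-chromen-7-ol
Product: 11 7-hydroxy-5-methoxy-2,2-dimethyl-8-(3-methylbut-2-en-1-yl)-2H-chromene-6-carbaldehyde, via salicyl alcohol 10 (not isolated)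
Conditions: MgCl2, Et3N, (CH2O)n, MeCN, reflux; then cold 1 M HCl
Reagents that add atoms: paraformaldehyde (as formaldehyde), C=O
Why: Casnati–Skattebøl ortho-formylation: the magnesium salt of phenol 9 delivers formaldehyde to the only free ring position, which is ortho to the hydroxyl, and salicyl alcohol 10 is oxidised in the same flask by hydride transfer to a second equivalent of formaldehyde, under conditions too mild to touch the chromene or prenyl alkenes.

Step 6
Reactants: 12 2,6-dihydroxybenzaldehyde
Product: 13 2,6-bis(tert-butyldimethylsilyloxy)benzaldehyde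
Conditions: TBSCl (2.5 equiv), imidazole (5 equiv), DMF, rt
Reagents that add atoms: tert-butyldimethylsilyl chloride, CC(C)(C)[Si](C)(C)Cl
Why: Imidazole-promoted O-silylation of both phenols; the bis-silyl ether should keep the ring B oxygens blocked through the acid steps that follow.

Step 7
Reactants: 13 2,6-bis(tert-butyldimethylsilyloxy)benzaldehyde
Product: 14 2,6-bis(tert-butyldimethylsilyloxy)styrene
Conditions: Ph3PCH3Br, KOtBu, THF, 0 °C; then 13, 0 °C → rt
Reagents that add atoms: methyltriphenylphosphonium bromide, C[P+](c1ccccc1)(c1ccccc1)c1ccccc1.[Br-]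
Why: Wittig methylenation of the non-enolisable aldehyde with the unstabilised ylide, which aryl silyl ethers should tolerate at low temperature.

Step 8
Reactants: 11 7-hydroxy-5-methoxy-2,2-dimethyl-8-(3-methylbut-2-en-1-yl)-2H-chromene-6-carbaldehyde; 14 2,6-bis(tert-butyldimethylsilyloxy)styrene
Product: 17 (2R,4R)-2',6'-bis(tert-butyldimethylsilyloxy)-4,5-dimethoxy-8-prenyl-6'',6''-dimethylpyrano[2'',3'':7,6]flavan (2,4-cis), via dimethyl acetal 15 (not isolated), via methoxy ortho-quinone methide 16 (not isolated)
Conditions: HC(OMe)3 (2 equiv), (R)-3,3'-bis(2,4,6-triisopropylphenyl)-1,1'-binaphthyl-2,2'-diyl hydrogen phosphate (10 mol %), 5 Å MS, PhMe, rt; then 14 (1.5 equiv), −20 °C → 0 °C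
Reagents that add atoms: trimethyl orthoformate, COC(OC)OC
Why: Proposed new method: the phosphoric acid should first catalyse acetalisation of 11 by the orthoformate and then ionise acetal 15 to the 4-methoxy ortho-quinone methide 16 (equivalently its O-protonated oxocarbenium form), which stays hydrogen-bonded or ion-paired to the chiral phosphate while the terminal CH2 of styrene 14 attacks C4 and the developing benzylic cation at C2, stabilised by the two ortho silyloxy groups, collapses onto the phenolic oxygen O1 in an asynchronous inverse-demand hetero-Diels–Alder reaction. The closest known reactions are the racemic acid-catalysed three-component chroman synthesis from salicylaldehydes, trimethyl orthoformate and styrenes, and chiral phosphoric acid-catalysed [4+2] reactions of ortho-quinone methides generated from ortho-hydroxybenzyl alcohols with electron-rich styrenes; enantiocontrol with the alkoxy-substituted quinone methide is the part not yet shown. Ring C is closed by this intermolecular [4+2] cycloaddition, C3–C4 forming ahead of O1–C2, the latter by six-membered C–O closure onto the benzylic cation. C2 is controlled by the catalyst, whose 2,4,6-triisopropylphenyl walls should shield one face of the bound oxadiene, and C4 follows from the endo-type arrangement that gives the 2,4-cis product, although its configuration is of no consequence later because C4 becomes the ketal carbon. Regiochemistry follows from polarity (nucleophilic CH2 to the electrophilic C4, cationic benzylic carbon to O1), and chemoselectivity for the terminal styrene over the chromene alkene (cis-disubstituted, next to a quaternary carbon) and the trisubstituted prenyl alkene rests on its lower hindrance and better stabilised cation, helped by the excess of 14. Since acetal 15 and both double-bond geometries of 16 interconvert through the same planar species, the step is stereoconvergent and only the facial selectivity at C2 has to be won.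

Step 9
Reactants: 17 (2R,4R)-2',6'-bis(tert-butyldimethylsilyloxy)-4,5-dimethoxy-8-prenyl-6'',6''-dimethylpyrano[2'',3'':7,6]flavan
Product: 18 (2R)-2',6'-bis(tert-butyldimethylsilyloxy)-5-methoxy-8-prenyl-6'',6''-dimethylpyrano[2'',3'':7,6]flavan-4-ol (both C4 epimers)
Conditions: pyridinium p-toluenesulfonate (20 mol %), THF/H2O 4:1, 40 °C
Reagents that add atoms: water, O
Why: Acid-catalysed SN1 solvolysis of the benzylic methyl ether: the three oxygen substituents of ring A make ionisation at C4 easy under weak acid, excess water captures the cation, the aryl silyl ethers and C2 should stay untouched, and the mixture of C4 epimers does not matter because C4 becomes a carbonyl in step 10.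

Step 10
Reactants: 18 (2R)-2',6'-bis(tert-butyldimethylsilyloxy)-5-methoxy-8-prenyl-6'',6''-dimethylpyrano[2'',3'':7,6]flavan-4-ol
Product: 19 (2R)-2',6'-bis(tert-butyldimethylsilyloxy)-5-methoxy-8-prenyl-6'',6''-dimethylpyrano[2'',3'':7,6]flavanone
Conditions: Dess–Martin periodinane, NaHCO3, CH2Cl2, 0 °C → rt
Reagents that add atoms: none
Why: Dess–Martin oxidation of the secondary benzylic alcohol to the aryl ketone under buffered, near-neutral conditions that should leave the alkenes, the silyl ethers and the C2 stereocentre untouched.

Step 11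
Reactants: 19 (2R)-2',6'-bis(tert-butyldimethylsilyloxy)-5-methoxy-8-prenyl-6'',6''-dimethylpyrano[2'',3'':7,6]flavanone
Product: 21 (2R,4R)-4,2'-epoxy-4,6'-dihydroxy-5-methoxy-8-prenyl-6'',6''-dimethylpyrano[2'',3'':7,6]flavan (CNP0170313.2), via dihydroxyflavanone 20 (not isolated)
Conditions: HF·pyridine, pyridine, THF, 0 °C → rt
Reagents that add atoms: none
Why: Fluoride cleavage of both aryl silyl ethers in a pyridine-buffered, non-basic medium (so that the flavanone does not open by retro-oxa-Michael elimination) frees flavanone 20, whose 2'-hydroxyl adds to the C4 carbonyl in an intramolecular hemiketalisation; the bridge can form only on the face of ring C that carries ring B, so the R configuration at C2 dictates the R configuration at C4.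

**Compound list**

1 | 5-methoxyresorcinol | COc1cc(O)cc(O)c1 | starting material
2 | 1-methoxy-3,5-bis(methoxymethoxy)benzene | COCOc1cc(OC)cc(OCOC)c1 | intermediate
3 | prenyl bromide (1-bromo-3-methylbut-2-ene) | CC(C)=CCBr | starting material
4 | [4-methoxy-2,6-bis(methoxymethoxy)phenyl]lithium | [Li]c1c(OCOC)cc(OC)cc1OCOC | intermediate
5 | 5-methoxy-1,3-bis(methoxymethoxy)-2-(3-methylbut-2-en-1-yl)benzene | COCOc1cc(OC)cc(OCOC)c1CC=C(C)C | intermediate
6 | 5-methoxy-2-(3-methylbut-2-en-1-yl)benzene-1,3-diol | COc1cc(O)c(CC=C(C)C)c(O)c1 | intermediate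
7 | 3-methylbut-2-enal | CC(C)=CC=O | starting material
8 | 1-oxatriene: 3-hydroxy-5-methoxy-2-prenyl-6-(3-methylbut-2-enylidene)cyclohexa-2,4-dien-1-one | O=C1C(CC=C(C)C)=C(O)C=C(OC)C1=CC=C(C)C | intermediate
9 | 5-methoxy-2,2-dimethyl-8-(3-methylbut-2-en-1-yl)-2H-chromen-7-ol | COc1cc(O)c(CC=C(C)C)c2OC(C)(C)C=Cc12 | intermediate
10 | 6-(hydroxymethyl)-5-methoxy-2,2-dimethyl-8-(3-methylbut-2-en-1-yl)-2H-chromen-7-ol | COc1c(CO)c(O)c(CC=C(C)C)c2OC(C)(C)C=Cc12 | intermediate
11 | 7-hydroxy-5-methoxy-2,2-dimethyl-8-(3-methylbut-2-en-1-yl)-2H-chromene-6-carbaldehyde | COc1c(C=O)c(O)c(CC=C(C)C)c2OC(C)(C)C=Cc12 | intermediate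
12 | 2,6-dihydroxybenzaldehyde | O=Cc1c(O)cccc1O | starting material
13 | 2,6-bis(tert-butyldimethylsilyloxy)benzaldehyde | O=Cc1c(O[Si](C)(C)C(C)(C)C)cccc1O[Si](C)(C)C(C)(C)C | intermediate
14 | 2,6-bis(tert-butyldimethylsilyloxy)styrene | C=Cc1c(O[Si](C)(C)C(C)(C)C)cccc1O[Si](C)(C)C(C)(C)C | intermediate
15 | 6-(dimethoxymethyl)-5-methoxy-2,2-dimethyl-8-prenyl-2H-chromen-7-ol | COc1c(C(OC)OC)c(O)c(CC=C(C)C)c2OC(C)(C)C=Cc12 | intermediate
16 | 5-methoxy-6-(methoxymethylidene)-2,2-dimethyl-8-prenyl-2H-chromen-7(6H)-one (4-methoxy ortho-quinone methide) | COC=C1C(=O)C(CC=C(C)C)=C2OC(C)(C)C=CC2=C1OC | intermediate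
17 | (2R,4R)-2',6'-bis(tert-butyldimethylsilyloxy)-4,5-dimethoxy-8-prenyl-6'',6''-dimethylpyrano[2'',3'':7,6]flavan (2,4-cis) | COc1c2c(c(CC=C(C)C)c3c1[C@H](OC)C[C@@H](O3)c1c(O[Si](C)(C)C(C)(C)C)cccc1O[Si](C)(C)C(C)(C)C)OC(C)(C)C=C2 | intermediate
18 | (2R)-2',6'-bis(tert-butyldimethylsilyloxy)-5-methoxy-8-prenyl-6'',6''-dimethylpyrano[2'',3'':7,6]flavan-4-ol (both C4 epimers) | COc1c2c(c(CC=C(C)C)c3c1C(O)C[C@@H](O3)c1c(O[Si](C)(C)C(C)(C)C)cccc1O[Si](C)(C)C(C)(C)C)OC(C)(C)C=C2 | intermediate
19 | (2R)-2',6'-bis(tert-butyldimethylsilyloxy)-5-methoxy-8-prenyl-6'',6''-dimethylpyrano[2'',3'':7,6]flavanone | COc1c2c(c(CC=C(C)C)c3c1C(=O)C[C@@H](O3)c1c(O[Si](C)(C)C(C)(C)C)cccc1O[Si](C)(C)C(C)(C)C)OC(C)(C)C=C2 | intermediate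
20 | (2R)-2',6'-dihydroxy-5-methoxy-8-prenyl-6'',6''-dimethylpyrano[2'',3'':7,6]flavanone | COc1c2c(c(CC=C(C)C)c3c1C(=O)C[C@@H](O3)c1c(O)cccc1O)OC(C)(C)C=C2 | intermediate
21 | (2R,4R)-4,2'-epoxy-4,6'-dihydroxy-5-methoxy-8-prenyl-6'',6''-dimethylpyrano[2'',3'':7,6]flavan (CNP0170313.2) | COc1c2c(c(CC=C(C)C)c3c1[C@@]1(O)C[C@@H](O3)c3c(O)cccc3O1)OC(C)(C)C=C2 | target

**Step count**

Total: 11 steps. Longest linear sequence: 9 steps (steps 1–5 and 8–11); the styrene branch (steps 6–7) joins at step 8.

**Steps most likely to fail**

Step 8 (the proposed new method). The phosphoric acid may be too weak to turn over acetal formation and ionisation of this very electron-rich, internally hydrogen-bonded aldehyde. The cationic quinone methide may be held too loosely by the phosphate, so that the two faces at C2 are poorly distinguished. The activated ring B arene may attack C4 in a Friedel–Crafts sense, or the styrene may oligomerise. Fallback by known chemistry, setting out from 11 and 14: the racemic three-component reaction with scandium tris(trifluoromethanesulfonate), Sc(OSO2CF3)3 (5 mol %), and HC(OMe)3 in CH2Cl2 at rt should give the racemic cis-4-methoxyflavan F1. The conditions of steps 9 and 10 should convert it into the racemic flavan-4-ol F2 and then the racemic flavanone F3. Kinetic resolution of F3 by asymmetric transfer hydrogenation follows, with RuCl(p-cymene)[(S,S)-N-(p-toluenesulfonyl)-1,2-diphenylethylenediamine] in HCO2H/Et3N at rt; the catalyst antipode is chosen so that the 2S ketone is the fast-reacting one. This should reduce the 2S ketone to the cis-(2S,4S)-flavan-4-ol F4, which is removed by chromatography, and leave the unreacted (2R)-flavanone. The fallback comes back to the route at 19.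

Step 9. After ionisation at C4 the cation may lose H3 (elimination to the flav-3-ene) or be captured internally by a silyloxy oxygen of ring B instead of water. The acid may also ionise the C2–O1 bond reversibly and erode the configuration at C2, or remove a silyl group. Fallback, setting out from 17: an oxidative instead of a hydrolytic conversion, with DDQ in CH2Cl2/pH 7 buffer at 0 °C. Hydride abstraction from C4–H (α to the methoxy group and benzylic to the trioxygenated ring A), addition of water to the oxocarbenium ion and loss of methanol from the hemiketal should give the ketone directly. No compound outside the list is formed (F0, none), and the fallback comes back to the route at 19.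

Step 11. If the medium turns basic, the flavanone may enolise and open by retro-oxa-Michael elimination to the 2'-hydroxychalcone before the hemiketal has closed, and reclosure would scramble C2. Silyl cleavage may also stop at the mono-silyl stage. Fallback, setting out from 18: the order of events is changed so that no carbonyl is present when the phenols are freed. Bu4NF in THF at 0 °C should give the (2R)-2',6'-dihydroxyflavan-4-ol F5, which is handled without acid because its benzylic alcohol ionises easily. Activated MnO2 in CH2Cl2 at rt should then oxidise the benzylic 4-hydroxyl selectively in the presence of the phenols. The fallback comes back to the route at 20, which closes to 21 as in step 11.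

**Further compounds**

F1 | step 8 | racemic cis-2',6'-bis(tert-butyldimethylsilyloxy)-4,5-dimethoxy-8-prenyl-6'',6''-dimethylpyrano[2'',3'':7,6]flavan | COc1c2c(c(CC=C(C)C)c3c1C(OC)CC(O3)c1c(O[Si](C)(C)C(C)(C)C)cccc1O[Si](C)(C)C(C)(C)C)OC(C)(C)C=C2
F2 | step 8 | racemic 2',6'-bis(tert-butyldimethylsilyloxy)-5-methoxy-8-prenyl-6'',6''-dimethylpyrano[2'',3'':7,6]flavan-4-ol | COc1c2c(c(CC=C(C)C)c3c1C(O)CC(O3)c1c(O[Si](C)(C)C(C)(C)C)cccc1O[Si](C)(C)C(C)(C)C)OC(C)(C)C=C2
F3 | step 8 | racemic 2',6'-bis(tert-butyldimethylsilyloxy)-5-methoxy-8-prenyl-6'',6''-dimethylpyrano[2'',3'':7,6]flavanone | COc1c2c(c(CC=C(C)C)c3c1C(=O)CC(O3)c1c(O[Si](C)(C)C(C)(C)C)cccc1O[Si](C)(C)C(C)(C)C)OC(C)(C)C=C2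
F4 | step 8 | (2S,4S)-cis-2',6'-bis(tert-butyldimethylsilyloxy)-5-methoxy-8-prenyl-6'',6''-dimethylpyrano[2'',3'':7,6]flavan-4-ol | COc1c2c(c(CC=C(C)C)c3c1[C@@H](O)C[C@H](O3)c1c(O[Si](C)(C)C(C)(C)C)cccc1O[Si](C)(C)C(C)(C)C)OC(C)(C)C=C2
F0 | step 9 | none | none
F5 | step 11 | (2R)-2',6'-dihydroxy-5-methoxy-8-prenyl-6'',6''-dimethylpyrano[2'',3'':7,6]flavan-4-ol (both C4 epimers) | COc1c2c(c(CC=C(C)C)c3c1C(O)C[C@@H](O3)c1c(O)cccc1O)OC(C)(C)C=C2
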